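A direct plan would keep all three purchased benzene rings and would attach the side chain to a finished chalcone.
It would condense 2',4'-dihydroxy-3'-methylacetophenone A1 with 4-hydroxybenzaldehyde A2 to chalcone A3, peracetylate it to A4 and brominate the aryl methyl group to A5.
A Stille coupling of A5 with the (Z)-stannane A6 would give allylic alcohol A7. O-Feruloylation of A7 would give triacetate A8, and removal of the three aryl acetates would end the plan.
The weakest step would be the radical benzylic bromination: the methyl group sits between two acetoxy groups, and bromine would also attack the enone C=C and the product itself (over-bromination).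
Next would be the sp3–sp2 tin coupling: oxidative addition at a di-ortho-substituted benzylic bromide would be slow, homocoupling would compete, and stoichiometric tin would have to be purged from a polar product.
The peracetylation/tri-deacetylation pair would add two operations without adding complexity, and the last one would have to spare the alkyl ferulate and avoid flavanone closure.

**New strategy.** Ring A is built last instead of bought. C2'–C5' is the four-carbon chain of methyl acetoacetate, whose α-carbon (the future C3', between both oxygenated carbons) is alkylated regioselectively. C1'–C6' is the alkyne of an enynone that already holds the chalcone enone. One Diels–Alder/aromatisation forms C1'–C2' and C5'–C6', joins the two halves and creates both ring-A phenols with the ferulate ester and the Z alkene already in place. The Z geometry is inherited from the ring of 3-methyl-2,5-dihydrofuran, opened by a feruloyl chloride. Benzylic bromination and tin coupling have no counterpart. Ring-A phenols are never protected, and the two remaining silyl ethers leave in the key-step flask.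

Key step: step 8

Assumption: the target has no stereocentre, so "single enantiomer" is read as the alkene geometries of the SMILES. The chalcone and ferulate C=C are E, and the side-chain C=C is Z (OCH2 cis to ArCH2).

**Route**

Step 1
Reactants: 1 2-methyl-2-vinyloxirane (isoprene monoxide, racemic)
Product: 2 3-methyl-2,5-dihydrofuran
Conditions: Cu(hfacac)2 (1 mol%), neat, 120 °C (sealed tube); product distilled out
Reagents that add atoms: none
Why: Copper(II)-catalysed vinyloxirane-to-2,5-dihydrofuran ring expansion, in which the tertiary allylic C–O bond opens and the alkoxide recloses on the far allyl terminus, and because a five-membered ring can hold only a cis alkene the two CH2 groups are locked on the same side of the C=C, which is the future Z geometry.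

Step 2
Reactants: 3 trans-ferulic acid; 4 tert-butyldimethylsilyl chloride
Product: 5 tert-butyldimethylsilyl (E)-3-[4-(tert-butyldimethylsilyloxy)-3-methoxyphenyl]prop-2-enoate
Conditions: TBSCl (2.3 equiv), imidazole (5 equiv), DMF, rt
Reagents that add atoms: tert-butyldimethylsilyl chloride, CC(C)(C)[Si](C)(C)Cl
Why: Imidazole-promoted silylation of both acidic OH groups, in which the silyl ester serves as the neutral entry to the acid chloride and the aryl silyl ether masks the one phenol that must pass through electrophilic and basic steps and later leaves in the flask of step 8.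

Step 3
Reactants: 5; 6 oxalyl chloride; 2
Product: 8 (2Z)-4-chloro-2-methylbut-2-en-1-yl (E)-3-[4-(tert-butyldimethylsilyloxy)-3-methoxyphenyl]prop-2-enoate, via (E)-3-[4-(tert-butyldimethylsilyloxy)-3-methoxyphenyl]prop-2-enoyl chloride 7 (not isolated)
Conditions: (COCl)2 (1.2 equiv), DMF (cat.), CH2Cl2, 0 °C to rt, evaporate; then 2 (1.5 equiv), ZnCl2 (5 mol%), CH2Cl2, −20 to 0 °C
Reagents that add atoms: oxalyl chloride, O=C(Cl)C(=O)Cl
Why: Conversion of a silyl ester into the acid chloride under neutral conditions followed by Lewis-acid-catalysed acylative cleavage of a cyclic ether, in which O-acylation of 2 gives an acyloxonium ion that chloride opens by SN2 at C5 (the prenyl-type CH2 next to CH=, less hindered and better activated than the methallyl-type C2), so that the ester C–O bond, the leaving group and the ring-derived Z alkene appear together.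

Step 4
Reactants: 8; 9 methyl acetoacetate
Product: 10 methyl (4Z)-2-acetyl-6-{[(E)-3-(4-tert-butyldimethylsilyloxy-3-methoxyphenyl)prop-2-enoyl]oxy}-5-methylhex-4-enoate (racemic at C2)
Conditions: 9 (1.5 equiv), NaH (1.4 equiv), THF/DMF (4:1), 0 °C; then 8, rt
Reagents that add atoms: none
Why: Acetoacetic ester alkylation, in which the soft enolate displaces the primary allylic chloride by SN2 (SN2′ would have to attack a fully substituted alkene carbon), no allyl cation or π-allyl metal intervenes so the Z alkene should be retained, and the new α-stereocentre is racemic and vanishes in step 5.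

Step 5
Reactants: 10; 11 trimethylsilyl trifluoromethanesulfonate
Product: 12 (2Z)-4-[1-methoxy-1,3-bis(trimethylsilyloxy)buta-1,3-dien-2-yl]-2-methylbut-2-en-1-yl (E)-3-[4-(tert-butyldimethylsilyloxy)-3-methoxyphenyl]prop-2-enoate (ketene-acetal geometry undefined and irrelevant)
Conditions: TMSOTf (2.4 equiv), Et3N (3.5 equiv), Et2O, 0 °C to rt; pentane extraction, used crude
Reagents that add atoms: trimethylsilyl trifluoromethanesulfonate, C[Si](C)(C)OS(=O)(=O)C(F)(F)F
Why: Soft double enolisation/O-silylation of a β-keto ester, which should first give the β-silyloxy enoate and then, by vinylogous deprotonation of the CH3 group of the silyl-activated ester, the 1,3-bis(silyloxy)diene, while the ferulate ester has no enolisable hydrogen and the buffered medium leaves the allylic ester alone.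

Step 6
Reactants: 13 4-(tert-butyldimethylsilyloxy)benzaldehyde; 14 diethyl {2-[methoxy(methyl)amino]-2-oxoethyl}phosphonate
Product: 15 (E)-3-[4-(tert-butyldimethylsilyloxy)phenyl]-N-methoxy-N-methylprop-2-enamide
Conditions: NaH (1.1 equiv), THF, 0 °C to rt
Reagents that add atoms: none
Why: Horner–Wadsworth–Emmons olefination with a stabilised phosphonoacetamide anion, whose reversible addition step should deliver the E alkene that becomes the chalcone C=C.

Step 7
Reactants: 15; 16 ethynylmagnesium bromide
Product: 17 (E)-1-[4-(tert-butyldimethylsilyloxy)phenyl]pent-1-en-4-yn-3-one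
Conditions: HC≡CMgBr (1.5 equiv), THF, 0 °C; inverse quench into cold 1 M HCl
Reagents that add atoms: ethynylmagnesium bromide, C#C[Mg]Br
Why: Weinreb ketone synthesis, in which the chelated tetrahedral intermediate stops at monoaddition and the inverse acidic quench protonates the released amine before it can add to the new ynone.

Step 8
Reactants: 12; 17
Product: 19 gemichalcone A, via cyclohexa-1,4-diene cycloadduct 18 (not isolated)
Conditions: 12 (1.3 equiv), BHT (cat.), PhMe, rt to 70 °C; then KHF2 (6 equiv), THF/MeOH, rt
Reagents that add atoms: none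
Why: A normal-electron-demand, strongly asynchronous Diels–Alder reaction is expected, in which the terminal CH2 of diene 12 (largest HOMO coefficient, pushed by all three oxygens) bonds to the terminal alkyne carbon of 17 (largest LUMO coefficient) to form C5'–C6' and the ketene-acetal carbon bonds to the ynone α-carbon to form C1'–C2', giving the cyclohexa-1,4-diene 18 with C2'(OMe)(OTMS), C1'(acyl)=C6'H, C5'H2 and C4'(OTMS)=C3'(side chain). Bifluoride then takes off the silyl groups, the C2' hemiketal expels methanol, the resulting 4H-dienone tautomerises to the resorcinol, and the two aryl silyl ethers fall in the same flask. The closest known reaction type is the Diels–Alder/aromatisation of 1,1,3-trioxygenated butadienes with acetylenic ketones and esters, which gives 4-acyl- and 4-carboalkoxyresorcinols with this "ortho/para" orientation. Ring A is the only ring closed, in a six-membered suprafacial [4+2] mode; no stereocentre survives (C2' of 18 is destroyed), and the three alkene geometries are spectators because no metal, strong acid or strong base is present. The step needs the alkyne to react ahead of the enone and enoate C=C bonds, which the unhindered terminal ynone secures against two β-aryl, donor-substituted alkenes. It also needs loss of methoxide rather than silanolate at C2', which fluoride attack at silicon secures.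

**Compound list**
1 | 2-methyl-2-vinyloxirane | CC1(C=C)CO1 | starting material
2 | 3-methyl-2,5-dihydrofuran | CC1=CCOC1 | intermediate
3 | trans-ferulic acid | COc1cc(/C=C/C(=O)O)ccc1O | starting material
4 | tert-butyldimethylsilyl chloride | CC(C)(C)[Si](C)(C)Cl | starting material (reagent)
5 | tert-butyldimethylsilyl (E)-3-[4-(tert-butyldimethylsilyloxy)-3-methoxyphenyl]prop-2-enoate | COc1cc(/C=C/C(=O)O[Si](C)(C)C(C)(C)C)ccc1O[Si](C)(C)C(C)(C)C | intermediate
6 | oxalyl chloride | O=C(Cl)C(=O)Cl | starting material (reagent)
7 | (E)-3-[4-(tert-butyldimethylsilyloxy)-3-methoxyphenyl]prop-2-enoyl chloride | COc1cc(/C=C/C(=O)Cl)ccc1O[Si](C)(C)C(C)(C)C | intermediate (not isolated)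
8 | (2Z)-4-chloro-2-methylbut-2-en-1-yl 4-O-TBS-(E)-ferulate | COc1cc(/C=C/C(=O)OC/C(C)=C\CCl)ccc1O[Si](C)(C)C(C)(C)C | intermediate
9 | methyl acetoacetate | COC(=O)CC(C)=O | starting material
10 | methyl (4Z)-2-acetyl-6-(4-O-TBS-(E)-feruloyloxy)-5-methylhex-4-enoate (racemic) | COc1cc(/C=C/C(=O)OC/C(C)=C\CC(C(C)=O)C(=O)OC)ccc1O[Si](C)(C)C(C)(C)C | intermediate
11 | trimethylsilyl trifluoromethanesulfonate | C[Si](C)(C)OS(=O)(=O)C(F)(F)F | starting material (reagent)
12 | 2-substituted 1-methoxy-1,3-bis(trimethylsilyloxy)buta-1,3-diene | COc1cc(/C=C/C(=O)OC/C(C)=C\CC(C(=C)O[Si](C)(C)C)=C(OC)O[Si](C)(C)C)ccc1O[Si](C)(C)C(C)(C)C | intermediate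
13 | 4-(tert-butyldimethylsilyloxy)benzaldehyde | O=Cc1ccc(O[Si](C)(C)C(C)(C)C)cc1 | starting material
14 | diethyl {2-[methoxy(methyl)amino]-2-oxoethyl}phosphonate | CCOP(=O)(CC(=O)N(C)OC)OCC | starting material
15 | (E)-3-[4-(tert-butyldimethylsilyloxy)phenyl]-N-methoxy-N-methylprop-2-enamide | CON(C)C(=O)/C=C/c1ccc(O[Si](C)(C)C(C)(C)C)cc1 | intermediate
16 | ethynylmagnesium bromide | C#C[Mg]Br | starting material (reagent)
17 | (E)-1-[4-(tert-butyldimethylsilyloxy)phenyl]pent-1-en-4-yn-3-one | C#CC(=O)/C=C/c1ccc(O[Si](C)(C)C(C)(C)C)cc1 | intermediate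
18 | cyclohexa-1,4-diene cycloadduct: C2'(OMe)(OTMS), C1'(acyl)=C6'H, C5'H2, C4'(OTMS)=C3'(side chain); racemic at C2' | COc1cc(/C=C/C(=O)OC/C(C)=C\CC2=C(O[Si](C)(C)C)CC=C(C(=O)/C=C/c3ccc(O[Si](C)(C)C(C)(C)C)cc3)C2(OC)O[Si](C)(C)C)ccc1O[Si](C)(C)C(C)(C)C | intermediate (not isolated)
19 | gemichalcone A | COc1cc(/C=C/C(=O)OC/C(C)=C\Cc2c(O)ccc(C(=O)/C=C/c3ccc(O)cc3)c2O)ccc1O | target

**Step count.** Total: 8 steps. Longest linear sequence: 5 steps (steps 2, 3, 4, 5 and 8, or equally steps 1, 3, 4, 5 and 8).

**Steps most likely to fail**

Step 8. The acyclic diene must reach a crowded s-cis conformation. A stepwise conjugate addition followed by silyl transfer could stop short of ring closure, or adventitious protons could hydrolyse the ketene acetal before it cycloadds.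
The fallback sets out from 8 and returns at 19. It replaces the acyclic diene by a ring-locked s-cis diene and aromatises by cycloreversion (Alder–Rickert reaction). Chloride 8 would C-alkylate 5,5-dimethylcyclohexane-1,3-dione F1 (K2CO3, aqueous acetone, rt) to the 2-substituted dione F2. TMSOTf/Et3N would give the 2-substituted 5,5-dimethyl-1,3-bis(trimethylsilyloxy)cyclohexa-1,3-diene F3. Heating F3 with 17 (PhMe, 80 °C, then xylene, 140 °C) would give the bicyclo[2.2.2]octa-2,5-diene adduct F4, which would lose 2-methylpropene to give 2',4'-bis-O-TMS-4,4'''-bis-O-TBS-gemichalcone A F5. KHF2 in THF/MeOH would then free 19.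

Step 3. Ionisation of the acyloxonium ion or of the product chloride to an allyl cation would erode the Z geometry or return chloride at the tertiary terminus, and the Lewis acid could oligomerise the dihydrofuran.
The fallback sets out from acid chloride 7 and returns at 8. It separates geometry, leaving group and ester into three classical operations on another Z-locked ring. Commercial 3-methylfuran-2(5H)-one F6 would be reduced with DIBAL-H (CH2Cl2, −78 °C to 0 °C) to (Z)-2-methylbut-2-ene-1,4-diol F7. One equivalent of MsCl with collidine and LiCl in DMF at 0 °C would mesylate and displace the less hindered, prenyl-type hydroxyl to give (Z)-4-chloro-2-methylbut-2-en-1-ol F8. Acylation of F8 with 7 (pyridine, CH2Cl2, 0 °C) would give 8.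

Step 7. The released N,O-dimethylhydroxylamine or excess acetylide could add in conjugate fashion to the newly formed ynone during the quench, or base could oligomerise it.
The fallback sets out from 15 and returns at 17, and it forms the ynone by a neutral oxidation with no amine present. DIBAL-H (THF, −78 °C) would reduce 15 to (E)-3-[4-(tert-butyldimethylsilyloxy)phenyl]prop-2-enal F9. Reagent 16 would add 1,2 to give racemic (E)-1-[4-(tert-butyldimethylsilyloxy)phenyl]pent-1-en-4-yn-3-ol F10. MnO2 (CH2Cl2, rt) would oxidise this doubly activated alcohol to 17.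

**Further compounds**
F1 | step 8 | 5,5-dimethylcyclohexane-1,3-dione | CC1(C)CC(=O)CC(=O)C1
F2 | step 8 | 2-[(2Z)-4-(4-O-TBS-(E)-feruloyloxy)-3-methylbut-2-enyl]-5,5-dimethylcyclohexane-1,3-dione | CC1(C)CC(=O)C(C/C=C(C)\COC(=O)/C=C/c2ccc(O[Si](C)(C)C(C)(C)C)c(OC)c2)C(=O)C1
F3 | step 8 | 2-substituted 5,5-dimethyl-1,3-bis(trimethylsilyloxy)cyclohexa-1,3-diene | C[Si](C)(C)OC1=C(C/C=C(C)\COC(=O)/C=C/c2ccc(O[Si](C)(C)C(C)(C)C)c(OC)c2)C(O[Si](C)(C)C)=CC(C)(C)C1
F4 | step 8 | bicyclo[2.2.2]octa-2,5-diene adduct (racemic) | C[Si](C)(C)OC12CC(C)(C)C(C=C1C(=O)/C=C/c3ccc(O[Si](C)(C)C(C)(C)C)cc3)C(O[Si](C)(C)C)=C2C/C=C(C)\COC(=O)/C=C/c4ccc(O[Si](C)(C)C(C)(C)C)c(OC)c4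
F5 | step 8 | 2',4'-bis-O-TMS-4,4'''-bis-O-TBS-gemichalcone A | COc1cc(/C=C/C(=O)OC/C(C)=C\Cc2c(O[Si](C)(C)C)ccc(C(=O)/C=C/c3ccc(O[Si](C)(C)C(C)(C)C)cc3)c2O[Si](C)(C)C)ccc1O[Si](C)(C)C(C)(C)C
F6 | step 3 | 3-methylfuran-2(5H)-one | CC1=CCOC1=O
F7 | step 3 | (Z)-2-methylbut-2-ene-1,4-diol | OC/C(C)=C\CO
F8 | step 3 | (Z)-4-chloro-2-methylbut-2-en-1-ol | OC/C(C)=C\CCl
F9 | step 7 | (E)-3-[4-(tert-butyldimethylsilyloxy)phenyl]prop-2-enal | O=C/C=C/c1ccc(O[Si](C)(C)C(C)(C)C)cc1
F10 | step 7 | (E)-1-[4-(tert-butyldimethylsilyloxy)phenyl]pent-1-en-4-yn-3-ol (racemic) | C#CC(O)/C=C/c1ccc(O[Si](C)(C)C(C)(C)C)cc1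
A1 | direct plan | 2',4'-dihydroxy-3'-methylacetophenone | CC(=O)c1ccc(O)c(C)c1O
A2 | direct plan | 4-hydroxybenzaldehyde | O=Cc1ccc(O)cc1
A3 | direct plan | (E)-1-(2,4-dihydroxy-3-methylphenyl)-3-(4-hydroxyphenyl)prop-2-en-1-one | Cc1c(O)ccc(C(=O)/C=C/c2ccc(O)cc2)c1O
A4 | direct plan | 3'-methylchalcone triacetate | Cc1c(OC(C)=O)ccc(C(=O)/C=C/c2ccc(OC(C)=O)cc2)c1OC(C)=O
A5 | direct plan | 3'-(bromomethyl)chalcone triacetate | BrCc1c(OC(C)=O)ccc(C(=O)/C=C/c2ccc(OC(C)=O)cc2)c1OC(C)=O
A6 | direct plan | (Z)-2-methyl-3-(tributylstannyl)prop-2-en-1-ol | OC/C(C)=C\[Sn](CCCC)(CCCC)CCCC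
A7 | direct plan | 3'-[(2Z)-4-hydroxy-3-methylbut-2-enyl]chalcone triacetate | OC/C(C)=C\Cc1c(OC(C)=O)ccc(C(=O)/C=C/c2ccc(OC(C)=O)cc2)c1OC(C)=O
A8 | direct plan | gemichalcone A 2',4',4-triacetate | COc1cc(/C=C/C(=O)OC/C(C)=C\Cc2c(OC(C)=O)ccc(C(=O)/C=C/c3ccc(OC(C)=O)cc3)c2OC(C)=O)ccc1O
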